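Assumption: the SMILES contains no stereocentre and rotation about the diaryl ether bonds is free. The compound is therefore achiral, there is no enantiomer to select, and only regiochemistry has to be controlled.

## Retrosynthetic overview

1. No ring is formed. Ring A (dibromo-methoxyphenyl) and ring B (tetrabromo-hydroxyphenyl) both come preformed from commercial bromophenols, and the one bond joining them, ring A carbon to ether oxygen, is the key bond.
2. This bond is cut with reversed polarity at oxygen. Ring B enters as tetrabromo-o-benzoquinone, whose carbonyl oxygen acts as an "ArO+" synthon, and ring A enters as an aryl carbanion (arylcopper). Two centres that are both normally nucleophilic (phenol O, anisole C) are joined.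
3. The aryl carbanion comes from 2,4,6-tribromoanisole by ortho-selective Br/Mg exchange, and the anisole comes from 2,4,6-tribromophenol by O-methylation.
4. The quinone comes from tetrabromocatechol by oxidation. Its two oxygens are equivalent, the second one emerges as the free OH, and reduction to the catechol level stops a second arylation, so no protecting group is needed.

## Route

Step 1
Reactants: 1 2,4,6-tribromophenol
Product: 2 2,4,6-tribromoanisole (1,3,5-tribromo-2-methoxybenzene)
Conditions: MeI (1.3 equiv), K2CO3 (1.5 equiv), acetone, reflux, 4 h
Reagents that add atoms: iodomethane, CI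
Why: Williamson ether synthesis, in which the acidic but hindered phenoxide (pKa about 6) is alkylated only on oxygen by the small SN2 electrophile MeI; no stereocentre is formed.

Step 2
Reactants: 3 3,4,5,6-tetrabromobenzene-1,2-diol (tetrabromocatechol)
Product: 4 3,4,5,6-tetrabromocyclohexa-3,5-diene-1,2-dione (o-bromanil)
Conditions: conc. HNO3 (2.5 equiv), AcOH, 15 °C to rt, 15 min; ice water, filter; recrystallise (CH2Cl2/hexane), dry in vacuo over P2O5
Reagents that add atoms: none
Why: Two-electron oxidation of a catechol to the o-quinone (the classical nitric acid preparation of o-bromanil), in which nitration cannot compete because every ring position carries bromine; fresh preparation gives the dry, catechol-free quinone that step 3 needs, and no stereocentre is formed.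

Step 3
Reactants: 2 2,4,6-tribromoanisole; 4 o-bromanil
Product: 9 2,3,4,5-tetrabromo-6-(3,5-dibromo-2-methoxyphenoxy)phenol (target), via aryl Grignard reagent 5 (not isolated), via arylcopper 6 (not isolated), via arylcopper catecholate 7 (not isolated), via copper phenolate 8 (not isolated)
Conditions: 2, iPrMgCl·LiCl (0.98 equiv), THF, −25 °C, 1 h; CuCl·2LiCl (1.0 equiv), −50 °C, 30 min; cannulate over 30 min into freshly dissolved 4 (1.3 equiv), THF, −78 °C, then to 0 °C, 2 h; aq Na2S2O4, 1 M HCl; SiO2 (hexane/EtOAc, 1% AcOH)
Reagents that add atoms: none
Why: Proposed new method: turbo-Grignard halogen–metal exchange (the two ortho bromines are equivalent and are favoured over the para one by the inductive and Mg-chelating OMe group) followed by Mg-to-Cu transmetalation gives monovalent arylcopper 6; the strongly oxidising, chelating o-quinone 4 adds oxidatively to it to give the square-planar trivalent copper aryl catecholate 7 (equally written as a divalent copper semiquinonate) with the aryl group cis to oxygen, so the quinone oxygen is the electrophilic partner of the aryl carbanion; C–O reductive elimination, the product-forming event of Chan–Lam and Ullmann ether syntheses and fastest for acidic oxygen ligands, then gives phenolate 8, which cannot react again because ring B has reached the catechol oxidation level; one aryl per copper and inverse addition into excess quinone suppress biaryl formation; the closest known reaction types are the oxidative coupling of aryl amidocuprates with chloranil, the oxidative addition of o-quinones to low-valent metals, and the O-attack of Grignard reagents on o-quinol acetates and hindered o-quinones; no stereocentre is formed.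

## Compound list

1 | 2,4,6-tribromophenol | Oc1c(Br)cc(Br)cc1Br | starting material
2 | 2,4,6-tribromoanisole | COc1c(Br)cc(Br)cc1Br | intermediate
3 | 3,4,5,6-tetrabromobenzene-1,2-diol (tetrabromocatechol) | Oc1c(O)c(Br)c(Br)c(Br)c1Br | starting material
4 | 3,4,5,6-tetrabromocyclohexa-3,5-diene-1,2-dione (o-bromanil) | O=C1C(=O)C(Br)=C(Br)C(Br)=C1Br | intermediate
5 | (3,5-dibromo-2-methoxyphenyl)magnesium chloride, LiCl complex (not isolated) | COc1c(Br)cc(Br)cc1[Mg]Cl | intermediate
6 | (3,5-dibromo-2-methoxyphenyl)copper, monovalent copper (not isolated) | COc1c(Br)cc(Br)cc1[Cu] | intermediate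
7 | (3,5-dibromo-2-methoxyphenyl)(3,4,5,6-tetrabromobenzene-1,2-diolato)copper, trivalent copper (not isolated) | COc1c(Br)cc(Br)cc1[Cu]1Oc2c(Br)c(Br)c(Br)c(Br)c2O1 | intermediate
8 | copper 2,3,4,5-tetrabromo-6-(3,5-dibromo-2-methoxyphenoxy)phenolate, monovalent copper (not isolated) | COc1c(Br)cc(Br)cc1Oc1c(O[Cu])c(Br)c(Br)c(Br)c1Br | intermediate
9 | 2,3,4,5-tetrabromo-6-(3,5-dibromo-2-methoxyphenoxy)phenol (achiral) | COc1c(Br)cc(Br)cc1Oc1c(O)c(Br)c(Br)c(Br)c1Br | target

## Step count and risks

Total step count: 3.
Longest linear sequence: 2 (1 → 2 → 9, or 3 → 4 → 9).
Compounds 2 and 4 are also catalogue items; if they are bought, only step 3 remains.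

**Most likely to fail, first: step 3.**
- Failure modes:
  - Outer-sphere electron transfer may give the biaryl or 2,4-dibromoanisole.
  - The aryl group may transfer to C4/C5 of the quinone with loss of bromide.
  - A minor para-magnesiated isomer may form; this is checked by an iodine quench of an aliquot.
- Fallback: the polarity is reversed on the ring A carbon instead of on oxygen. It sets out from 5 (made from 2 as in step 3) and comes back at 9. Quenching 5 with I2 (THF, −25 °C to rt) gives 1,5-dibromo-3-iodo-2-methoxybenzene F1. One-pot oxidation and arene capture (mCPBA, TsOH·H2O, MeCN, 77 °C, then 1,3,5-trimethoxybenzene) gives the trivalent iodine salt (3,5-dibromo-2-methoxyphenyl)(2,4,6-trimethoxyphenyl)iodonium 4-methylbenzenesulfonate F2. Metal-free O-arylation of the monoanion of 3 (3 equiv of 3, 3 equiv of K2CO3, MeCN, 60 °C) then transfers the less electron-rich, ortho-substituted aryl group by ligand coupling and gives 9. The excess of 3 and its steric crowding hold the reaction at mono-arylation.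

**Second: step 2.**
- Failure modes: ring cleavage by over-oxidation, or a wet or partly reduced quinone that protonates 6.
- Fallback: ring B stays at the catechol oxidation level and air supplies the oxidising equivalents. It sets out from 3 (together with 5) and comes back at 9. Mono-protection of 3 (MOMCl 1.0 equiv, iPr2NEt 1.0 equiv, CH2Cl2, 0 °C) gives 2,3,4,5-tetrabromo-6-(methoxymethoxy)phenol F3. Quenching 5 with B(OMe)3 and then 1 M HCl gives (3,5-dibromo-2-methoxyphenyl)boronic acid F4. Chan–Lam–Evans coupling of F3 with F4 (Cu(OAc)2 1 equiv, pyridine, 4 Å molecular sieves, CH2Cl2, air, rt) tolerates phenols flanked by two ortho substituents. It gives 1,2,3,4-tetrabromo-5-(3,5-dibromo-2-methoxyphenoxy)-6-(methoxymethoxy)benzene F5. HCl in MeOH at 50 °C removes the acetal and gives 9, and the aryl methyl ether survives.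

**Third: step 1.**
- Failure mode: slow alkylation of the doubly ortho-flanked phenoxide (low risk).
- Fallback: Mitsunobu etherification, which sets out from 1 and comes back at 2 (MeOH, PPh3, DIAD, THF, 0 °C to rt). The acidic phenol serves as the pronucleophile and the methoxyphosphonium ion is the carbon electrophile, so no phenoxide has to be preformed and no new compound is made.

## Further compounds

F1 | step 3 | 1,5-dibromo-3-iodo-2-methoxybenzene | COc1c(Br)cc(Br)cc1I
F2 | step 3 | (3,5-dibromo-2-methoxyphenyl)(2,4,6-trimethoxyphenyl)iodonium 4-methylbenzenesulfonate | COc1c(Br)cc(Br)cc1[I+]c1c(OC)cc(OC)cc1OC.Cc1ccc(cc1)S(=O)(=O)[O-]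
F3 | step 2 | 2,3,4,5-tetrabromo-6-(methoxymethoxy)phenol | COCOc1c(O)c(Br)c(Br)c(Br)c1Br
F4 | step 2 | (3,5-dibromo-2-methoxyphenyl)boronic acid | COc1c(Br)cc(Br)cc1B(O)O
F5 | step 2 | 1,2,3,4-tetrabromo-5-(3,5-dibromo-2-methoxyphenoxy)-6-(methoxymethoxy)benzene | COCOc1c(Oc2cc(Br)cc(Br)c2OC)c(Br)c(Br)c(Br)c1Br
F0 | step 1 | none | none
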